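(The numbers in the tables are calculated on assumed constants; scatter was added.)

Time is what you read first: from 12.0 h to 30.0 h the product of the green run reads 31.8%, 32.4% and 31.4%, flat within the scatter of 1 percentage point, so you can freeze one quantity and leave the rates aside.

| setting | teal | green | flask |
|---|---|---|---|
| substrate | 0.54 M | 1.1 M | 0.54 M |
| salt in the second phase | 1.08 M | 1.08 M | 1.08 M |
| spent carrier | 27 mM | 27 mM | 27 mM |
| impurity | 23 mM | 23 mM | 23 mM |
| remark | the very flask that is asked about, followed so far | run made earlier |  |
| time |  |  | 3.0 d |
| volume of the second phase over the first |  |  | 1.0 |

- teal (time / h: substrate / %, product / %): 1.00: 83.3, 17.0; 1.50: 77.6, 18.6; 2.50: 71.4, 29.2; 4.00: 65.1, 35.7; 6.00: 60.8, 38.9; 8.00: 55.1, 42.8; 12.0: 56.5, 46.3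
- green (time / h: substrate / %, product / %): 2.50: 79.0, 19.6; 4.00: 74.1, 25.7; 5.00: 73.2, 26.7; 8.00: 69.6, 30.4; 12.0: 66.3, 31.8; 20.0: 66.6, 32.4; 30.0: 69.6, 31.4

(readings scatter by 1 percentage point)

- in the second phase: salt in the second phase, spent salt in the second phase; everything else is in the first
- charges count per volume of the first phase; a concentration in a rate is the amount of a species over the volume of its own phase; every rate counts per litre of the first phase
- on the list of suspects stand: substrate + fresh carrier <-> product + spent carrier; spent carrier + salt in the second phase <-> fresh carrier + spent salt in the second phase; fresh carrier + impurity -> spent catalyst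
- the earlier runs hold the two phases in the same ratio of volumes as the flask asked about
- the reaction counts as stopped when no species that holds the substrate changes by six tenths of a point or more over the second half of the time

- at 3.0 d, what has stopped the reaction, if anything has (forward and back rates have come level / no working catalyst is left / all of the substrate has reacted / it is still moving / the salt in the second phase has run out first)
- part of the substrate gone at 3.0 d
- the product standing at 3.0 d, as a percentage of the substrate charged

Keep the books on the substrate, the limiting reagent, because in the teal flask 0.54 M of it faces 1.08 M of salt in the second phase. Each mole that reacts becomes a mole of product and, through the carrier, turns a mole of salt into spent salt. A second entry belongs to the impurity: the 23 mM of it is less than the 27 mM of spent carrier, and I book one salt for each carrier it destroys. The phases have equal volumes, so the books close on Q = c(product) c(spent salt) / (c(substrate) c(salt)). The mean green plateau puts 0.351 M of product in that ledger and gives Q = 0.247, the plateau quotient, which is a reading that carries the scatter of the plateau and which I use as my estimate of the equilibrium constant of the net reaction. Setting this Q on the teal ledger and solving the quadratic, I get 0.237 M of product, or 43.9% of the charge.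

The forecast says forward and back rates have come level, with 44.5% gone and 44.3% of product, a little above my figure; of the green plateau it says “I read this as a true equilibrium”.

The flask gives forward and back rates have come level, with 45.0% gone and 45.0% of product, and the product already stood at 44.7% after 0.600 d.

    substrate + fresh carrier ⇌ product + spent carrier (K = 0.340, k = 1.27 M⁻¹ min⁻¹)
    spent carrier + salt in the second phase ⇌ fresh carrier + spent salt in the second phase (K = 0.797, k = 0.878 M⁻¹ min⁻¹)
    fresh carrier + impurity → spent catalyst (k = 61.6 M⁻¹ min⁻¹)

The product reckoned with the quotient 0.247 stands 1.1 points under the flask, from one plateau and no rate. With 0.22 M of substrate and the other charges held, the same Q gives 0.131 M of product, 59.5% of that charge. The computed neighbour stands at 60.9%.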